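A small saturation concentration of coupling partner, 10 mM, is less than the 0.050 M of starting material fed into this flask.

starting material 0.050 M (fed, over 50 s); gas 10 mM (held); time 50 s

    starting material + coupling partner → first product + released group (k1 = 5.63 /M/s)
    coupling partner + first product → bis adduct + released group (k2 = 0.718 /M/s)
    coupling partner + released group ⇌ idle adduct A, settled at all times (K3 = 7730 /M)
    coupling partner + bis adduct ⇌ idle adduct B, settled at all times (K4 = 34 /M)
    gas ⇌ coupling partner, rate k5*(csat - [coupling partner]) (k5 = 0.0343 /s, csat = 10 mM)

- part of the starting material that has reacted at 50 s
- share of free coupling partner in free coupling partner and idle adduct A together, at 50 s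

- what is said of bis adduct includes idle adduct B
- what is said of released group includes idle adduct A
- at the start none of coupling partner is dissolved
- run time (flask): 50 s

At full transfer the gas delivers 0.343 mM/s, or 17.1 mM over the run. Follow one dissolved molecule of coupling partner through a small table of its forks, one row each.

First row, starting material: at the whole charge the molecule's half-life is 2.5 s, shorter than the 20.2 s of transfer, so with that much starting material present transfer is the rate-limiting step.

Next row, released group: each turnover frees one, and it is half bound at 0.129 mM of free partner, far less than saturation, so it parks a further molecule as idle adduct A.

Last row, first product: at equal concentrations step 1 is faster than step 2 by a selectivity factor of 7.84, so this row is dropped.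

Read down, the rows set a price of two partners per turnover: one consumed, one parked. The supply therefore buys 17.1% of the charge. Call this the reach, the gas delivered at full transfer divided by twice the charge.

The reach is this reckoning's first answer. For the second, step 1 must pass half the supply at the end, with the charge less the reach present, which asks for 0.735 mM of free partner. Idle adduct A then stands at 7.29 mM, a share of 9.16%.

The forecast gave 15.5% (13.5% to 17.5%) and 10.5% (8% to 13.5%), holding that “The run is limited by gas transfer”.

The simulation gives 14.9% and 10.5%.

Transfer ran evenly, with 48% of its turnover done at 25.0 s, while step 1, as starting material built up, had 6.1% of its turnover done at 10.0 s and its midpoint at 29.4 s. Free partner made up 95.7% of free partner and idle adduct A together at 5.00 s, and 10.5% at 50 s. The reach stands 2.2 percentage points above this flask's conversion. Scaled to the neighbour charged with 0.085 M, it becomes 10.1%, and that neighbour gives 9.86%.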